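The earlier runs and the new flask are simulated from invented constants; the scatter is artificial.

**The decision.** By 6.00 d Saturday's flask has slowed badly, and what we do at 8.0 d depends on whether its enzyme can still work. The four options are weighed below.

| flask | starting material | second substrate | free enzyme | remark | time |
|---|---|---|---|---|---|
| Saturday's | 0.14 M | 0.28 M | 14 µM | the very flask that is asked about, followed so far |  |
| Tuesday's | 0.14 M | 0.19 M | 14 µM | run made earlier |  |
| flask | 0.14 M | 0.280 M | 14 µM |  | 8.0 d |

- Saturday's (time / d: target / %, starting material / %): 0.500: 5.6, 94.5; 1.25: 10.4, 88.3; 3.00: 15.7, 80.4; 6.00: 15.4, 74.7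
- Tuesday's (time / d: target / %, starting material / %): 0.208: 1.8, 97.6; 0.417: 3.8, 96.3; 1.04: 8.5, 91.0; 2.50: 14.7, 82.3

(each reading ± 0.3 percentage points)

- blue: at 8.0 d take out 90% of the first product then present, then wait 4.0 d
- grey: at 8.0 d add second substrate, 50.0% of the amount charged, then wait 4.0 d
- red: at 8.0 d add free enzyme, 100% of the amount charged, then wait 4.0 d
- violet: change nothing and wait 4.0 d more

- target, in percent of the starting material first charged, at 8.0 d
- what to do for the largest gain in target; "none" if nothing gains more than 2 percentage points (blue / grey / red / violet / none)
- target present, in percent of the starting material first charged, after grey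
- target present, in percent of the starting material first charged, after violet

- additions leave the volume as it is
- candidate steps: starting material + free enzyme <-> first complex; first complex <-> loaded enzyme + first product; second substrate + loaded enzyme <-> second complex; second complex -> free enzyme + target; free enzyme -> spent catalyst; target -> over-reaction product

**Counting half-lives.** Saturday's flask used starting material at 0.110 d⁻¹ of its charge over the first 0.500 d, but at 0.0190 d⁻¹ between 3.00 d and 6.00 d, far slower. With 74.7% of the starting material still there at 6.00 d, we read this as the catalyst dying, and the two rates read as a half-life of the rate of 1.68 d. Adding the tail of that decay to what was used by 6.00 d gives an estimated final consumption of 27.8% of the charge. That is a turnover budget of 2780 molecules of starting material per enzyme charged, the usual turnover number.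

**Our choice.** Saturday's curve gives 17.9% used at 2.50 d, and Tuesday's run, with less second substrate, read 17.7% there, so we expect no gain from grey. By our count, 4.76 half-lives have passed at 8.0 d and 1 percentage point of the budget remains. Between 3.00 d and 6.00 d Saturday's target read 15.7% and then 15.4% while 5.7 points of starting material went, so we read target as being lost. We expect blue and violet to lose target as well. We choose red, since a second charge of free enzyme is a second budget, which we put near 27.8% of the charge, more than what remains.

**The forecast.** It says “This suggests free enzyme dies, so the total turnover is roughly fixed”. It gives 12.9% now, 8.6% after grey and 8.4% after violet, and it picks red.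

**The result.** The flask gives 13.1%, 8.46% after grey and 8.45% after violet. Red is best, at 7.6 points against −4.6 points for violet.

    starting material + free enzyme ⇌ first complex (K = 8.30 M⁻¹, k = 29.0 M⁻¹ s⁻¹)
    first complex ⇌ loaded enzyme + first product (K = 0.370 M, k = 0.0260 s⁻¹)
    second substrate + loaded enzyme ⇌ second complex (K = 46.0 M⁻¹, k = 0.850 M⁻¹ s⁻¹)
    second complex → free enzyme + target (k = 1.50 s⁻¹)
    free enzyme → spent catalyst (k = 9.00 × 10⁻⁶ s⁻¹)
    target → over-reaction product (k = 1.50 × 10⁻⁶ s⁻¹)

**Neighbour flask.** Saturday's flask, left to run, had consumed 28.2% of its starting material at 80.0 d, close to the budget of 27.8%. The same 2780 per enzyme, applied to a neighbour charged with 8.4 × 10⁻⁶ M of free enzyme, gives 16.7%. That neighbour had used 17.2% at 8.00 d, with 94.5% of its catalyst spent. That neighbour held 8.41% of target at 8.00 d.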